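Substrate, coupling partner and by-product meet in the main step, whose by-product speeds that same step (autocatalysis), while target can take a further substrate in a side step.

| flask | substrate | coupling partner | remark | time |
|---|---|---|---|---|
| spring | 20 mM | 80.0 mM | one stirred flow tank at steady state, fed with the mixture as stated, mean residence time 4.0 d |  |
| autumn | 20 mM | 80.0 mM | a closed flask charged with all of it at once and left for 4.0 d | 4.0 d |
| winter | 20 mM (fed, over 4.00 d) | 80.0 mM | a stirred flask in which substrate is dosed at a steady rate over 4.00 d without added volume, worked up at 4.0 d | 4.0 d |
| midnight | 20 mM | 80.0 mM | plug flow through a tube for 4.0 d, no back-mixing | 4.0 d |

    substrate + coupling partner + by-product → target + 2 by-product (k1 = 180 L² mol⁻² h⁻¹)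
    substrate + target → side product (k2 = 13 L mol⁻¹ h⁻¹)
    substrate + coupling partner → target + by-product (k3 = 7.7 × 10⁻⁴ L mol⁻¹ h⁻¹)

- percentages count the substrate that a species holds: one side product counts as two
- the stated concentrations are those of everything mixed, before any reaction; amounts are the same in each set-up
- the feed brings no volume worth counting
- run time (autumn): 4.0 d

* the set-up with the highest amount of target at the outlet or at the end, in percent of the substrate put in ("none" if the first two lie within 2 percentage points) (spring / autumn / winter / midnight / none)
* amount of target at the outlet or at the end, in percent of the substrate put in, spring
* amount of target at the outlet or at the end, in percent of the substrate put in, autumn
* amount of target at the outlet or at the end, in percent of the substrate put in, winter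
* amount of target at the outlet or at the end, in percent of the substrate put in, midnight

Start with the autumn flask. It holds no by-product at first, so the uncatalysed step must seed it. That step's substrate half-life of 470 d is far longer than the 4.0 d run, so treat it as a seed and nothing else. With substrate and coupling partner at their charged levels, by-product doubles every 2.41 h. Extrapolated, that growth crosses the size of the charge after about 29.3 h; this is an estimate of the lag, not a level the flask attains, and it is shorter than the run.

Now compare the two steps that consume substrate at one moment. Substrate stands in both rates and cancels:

side step / main step = split number × target / by-product

The value 0.903 at the charge is the split number (a selectivity factor), the side step's constant over the main step's constant times the coupling partner concentration. Side product removes target but leaves by-product standing. With the split number held, target therefore keeps a steady share of by-product, and each target left has cost this much substrate: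

substrate used = target × (1 + 2 × split number)

Next ask how the comparison drifts. Take the whole 20 mM of substrate, the limiting reagent, as used. Coupling partner then falls to 66.4 mM, and the split number rises to 1.09. The autumn flask passes through these values, so use the mean coupling partner, which gives a split number of 0.986:

target, autumn = 33.6 %

The midnight tube is that flask along a length, so it gets the same figure. The spring tank sits at the end composition, and its steady by-product balance leaves 0.871 mM of substrate:

target, spring = 30.1 %

For the winter flask, commit to a bound from the split number at the charge: 35.6 %. That bound stands higher than the autumn figure, so my reckoning leaves the winter flask unplaced.

The forecast gives 33 % for autumn and midnight, 30.4 % for spring, 31.5 % for winter, and best: none. Its ground is that the ratio of the two steps “does not depend on substrate”. Its autumn figure is lower than mine, and its spring figure is higher.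

The result is 33.0 % target in the autumn flask and the midnight tube, 31.4 % in the winter flask and 30.5 % in the spring tank, so best is none. The autumn flask ends with 67.0 % of the charged substrate in side product. Now put the split number to the spring tank, where coupling partner stands at 67.4 mM. There it reads 1.07, and with 4.29 % of the substrate still at the outlet, the rule gives 30.4 % target.

All constants belong to no real substance, and the outcome is calculated.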